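## Structural features

The target is a single carbocycle, a cyclohex-1-ene whose C1 carries a methyl ester conjugated with C1=C2. All stereochemistry lies in three adjacent oxygenated ring carbons, C3 (R, allylic), C4 (S) and C5 (R), and in the alpha-carbons of two (R)-2-methylbutanoyl groups. O3 and O4 are cis and O4 and O5 are trans, the shikimate pattern. O3 carries an acetate; O4 and O5 carry the same branched ester. Fragile points are:
- the allylic acetate, which can ionise or eliminate towards a benzoate;
- acyl migration between neighbouring oxygens;
- any ring ketone at C3 or C4, which aromatises by enolisation and loss of a beta-oxygen;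
- the alpha-centre of the branched acid under basic acylation.

The real difficulty is the absolute configuration of the triol combined with a regiodefined triester on three neighbouring secondary oxygens, not the carbon skeleton. The key step treats C3–C4–C5 as a dihydroxyacetone-type C3 unit with C4 as the ketone. It treats C2–C1(CO2Me)–C6 as a 2-carboxyallyl unit with C6 at the halide level and C2 at the aldehyde level. The cyclohexene is then the alpha,alpha′-annulation product of a ketone. The acetal across O3 and O5 makes it a 2,4-dioxabicyclo[3.3.1]nonene with the ketone on the one-atom bridge.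

## Logic of the disconnections

18 to 17 and 13: the acyl C–O bond at O4 is cut. The last step is then an acylation of the only free hydroxyl, and the second branched ester becomes a reagent. The forward step must acylate faster than the acetyl group of 17 can shift from O3 to O4, and must not epimerise 13.

17 to 15: the acetyl C–O bond at O3 is cut. The cis-3,4-diol of 15 can be differentiated through a cyclic orthoester that opens to the ester on the pseudoaxial oxygen, so no protecting group is needed. The demand is regioselective opening.

15 to 14: the two acetal C–O bonds are cut. This is a plain deprotection; the demand is that the C5 ester and the enoate survive aqueous acid.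

14 to 12 and 13: the C5–O bond is cut, not the acyl bond. In 12 the C5 oxygen has the wrong configuration, so forming this bond with the carboxylate of 13 as nucleophile corrects C5 and installs the first branched ester in one operation. The demand is clean substitution with inversion at a secondary carbinol next to the ring CH2, without elimination towards C6.

12 to 10 through 11: the C4–H bond is cut and the acetal is moved back from O3/O4 to O3/O5. The bridged ketone 10 offers hydride only one face, which sets C4 cis to both flanking oxygens. The strained bridging acetal of 11 can then relax to the fused one, which frees O5 alone. The gain is one stereocentre from substrate control and a singled-out O5. The demands are face selectivity and a regioselective acetal shift.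

10 to 7 and 4: C5–C6 and C2–C3 are cut. This removes the ring and both ring stereocentres in one operation and leaves a chiral ketone derivative and an achiral allyl unit. The forward step must form C5–C6 first (by SN2), close C2–C3 by conjugate addition and not by acylation, and close cis.

7 to 5 and 6, and 4 to 3 to 1: the C=N bond, the C–Br bond, and then the formyl C–C and enol O–CH3 bonds are cut. All are standard condensations or a radical bromination and lead to purchasable materials.

## Other disconnections considered

Alternative 1: The cut is at C1–C2 and C5–C6. The ring is read as the [4+2] adduct of furan A1 (C2 to C5 and the later O5) with the acrylic unit of 3-acryloyloxazolidin-2-one A2 (C1, C6, carboxyl carbon). The forward key step would be the endo cycloaddition of A1 and A2 under Cu(SbF6)2 (divalent copper) with a tert-butyl bis(oxazoline) ligand, giving the 7-oxabicyclo[2.2.1]heptene A3.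
- In favour: it is catalytic in chiral information and builds both ring bonds at once from bulk chemicals. It belongs to a well-established class of Lewis-acid-catalysed cycloadditions, so on precedent it is better than the chosen plan.
- The rigid bicycle would direct cis-dihydroxylation to the face of the oxygen bridge. Acetalisation, exchange of the imide for the methyl ester and eliminative opening of the bridge from the ester enolate would lead to 12, the intermediate of the chosen route. Both plans would then share the C5 inversion and the whole endgame, so on stereochemical outcome they are equal.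
- Against: furan adducts revert easily, so the cycloaddition and following steps must be kept cold. OsO4 and a hexafluoroantimonate salt are needed. About four functional-group steps separate A3 from 12, so the count up to 12 is about equal to that of the chosen plan.
- Comparison: the chosen plan reaches 12 through the annulation with a recoverable auxiliary, but the alternative is the safer way to 12.

Alternative 2: Three bonds are cut: C5–C6, C3–C4 and C1=C2. This gives 4-methoxybenzyloxyacetaldehyde A4 (C4, C5), methyl 2-(diethoxyphosphoryl)acrylate A5 (C1, C6, carboxyl) and tert-butyldimethylsilyloxyacetaldehyde A6 (C2, C3). Forward, a prolinol-ether enamine of A4 would add to A5. The resulting aldehyde would accept an amino-acid-derived enamine of A6 in an anti-selective aldol reaction. Cs2CO3 would then close the ring by intramolecular Horner–Wadsworth–Emmons olefination to the shikimate ester A7.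
- In favour: one flask, no inversion, and all three stereocentres in the natural configuration. The protecting pattern (O3 silyl, O4 free, O5 benzyl-type) keeps O3 distinct from O4 and O5 to the end. Some four to five further steps would suffice, so in step economy and in the fit of the protecting groups this plan is better than the chosen one.
- Against: two amine catalysts and a carbonate base must act in sequence in one pot. The aldol is a crossed reaction between two enolisable alpha-oxy aldehydes, in which the branched Michael adduct must be the acceptor and A6 must not dimerise. The alpha-alkoxy aldehyde centre (C5) and a silyl ether next to a free hydroxyl are both base-labile under the olefination conditions.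
- Comparison: each event has precedent of its type, as do the two bond formations of the chosen key step taken singly, so on mechanism the plans are comparable. The chosen plan offers a bicyclic product that cannot epimerise; the alternative offers brevity.

Alternative 3: Only C1–C6 is cut. The ring opens to a seven-carbon chain whose C3, C4 and C5 are C2, C3 and C4 of D-lyxose A8; the precursor would be the acyclic iodo-enoate A9. Forward, PBu3 would add to C2 of A9, the ester enolate would displace the primary iodide at C6 (6-exo-tet), and base would expel the phosphine to restore C1=C2, giving the protected shikimate A10.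
- In favour: every stereocentre comes from the chiral pool in the natural configuration, with no stereoselective step and no inversion. The closure is a favoured exo alkylation. In stereochemical security this plan is better than the chosen one.
- Against: A9 needs a longer linear preparation from A8 (selective protection, chain extension to the enoate with the risk of oxa-conjugate addition of the freed hydroxyl, silylation, iodination), so step economy is worse. The phosphine-mediated alkylation is established mainly for enones, and enoates are weaker acceptors.
- Comparison: the acetonide of A10 ties O3 and O4 together, so the acetate at O3 would need the same orthoester opening as in the chosen route; the plans are equal on that point.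

Key step: step 4

Remark (correction): alkylation of the SAMP azaenolate of this dioxanone gives the S configuration at the alkylated carbon, so SAMP leads to the (1S,5R) bicyclic ketone 10 and the mirror-image auxiliary to its enantiomer; the (1S,5R) compound is the one the route needs.

Remark (assumption): in 10 the gem-dimethyl acetal cannot sit in a chair (its inner methyl would collide with C7), so the acetal carbon and one methyl cover the carbonyl face on the acetal side; hydride is therefore taken to enter from the alkene side, which gives the all-cis alcohol 11 and makes C5 the centre to invert.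

## Route

Step 1
Reactants: 1 methyl propanoate
Product: 3 methyl (2E)-3-methoxy-2-methylprop-2-enoate, via sodium enolate of methyl 2-formylpropanoate 2 (not isolated)
Conditions: NaH, HCO2Me, THF, 0 °C → rt; then Me2SO4, DMF, rt
Reagents that add atoms: methyl formate (COC=O); dimethyl sulfate (COS(=O)(=O)OC)
Why: Crossed Claisen condensation with the non-enolisable formate gives the stabilised enolate 2, which the hard methylating agent alkylates on oxygen; the E isomer (methoxy trans to the ester) is the thermodynamically preferred one, and the alkene geometry is lost later in the addition–elimination in any case.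

Step 2
Reactants: 3 methyl (2E)-3-methoxy-2-methylprop-2-enoate
Product: 4 methyl (2Z)-2-(bromomethyl)-3-methoxyprop-2-enoate
Conditions: NBS, AIBN (cat.), PhCF3, 80 °C
Reagents that add atoms: N-bromosuccinimide (O=C1CCC(=O)N1Br)
Why: Wohl–Ziegler bromination; the 2-methyl group holds the only allylic C–H bonds, and the low bromine concentration in a non-polar solvent favours hydrogen abstraction over ionic addition to the enol ether; the descriptor changes from E to Z only because CH2Br outranks the ester.

Step 3
Reactants: 5 2,2-dimethyl-1,3-dioxan-5-one; 6 (S)-1-amino-2-(methoxymethyl)pyrrolidine (SAMP)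
Product: 7 (2S)-N-(2,2-dimethyl-1,3-dioxan-5-ylidene)-2-(methoxymethyl)pyrrolidin-1-amine (SAMP hydrazone of 5)
Conditions: toluene, 4 Å MS, 60 °C
Reagents that add atoms: none
Why: Hydrazone condensation of an unhindered ketone with a 1,1-disubstituted hydrazine, driven by removal of water; the ring is symmetric, so no C=N isomer problem arises.

Step 4
Reactants: 7 SAMP hydrazone of 2,2-dimethyl-1,3-dioxan-5-one; 4 methyl (2Z)-2-(bromomethyl)-3-methoxyprop-2-enoate
Product: 10 methyl (1S,5R)-3,3-dimethyl-9-oxo-2,4-dioxabicyclo[3.3.1]non-6-ene-7-carboxylate, via monoalkylated hydrazone 8 (not isolated), via bicyclic hydrazone 9 (not isolated)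
Conditions: t-BuLi, THF, −78 °C; 4, −100 °C → rt; LiN(i-Pr)2, −78 → 0 °C; then sat. aq. (CO2H)2, Et2O, rt
Reagents that add atoms: water (O)
Why: Proposed new method: t-BuLi gives the lithium azaenolate of 7, which should displace the primary allylic bromide of 4 by SN2 (C5–C6), because the donor-substituted acrylate is a poor conjugate acceptor at −100 °C; the auxiliary sets C5 as S, the usual sense for alkylations of this hydrazone. LiN(i-Pr)2, chosen instead of a second charge of t-BuLi to spare the ester, then deprotonates the unsubstituted alpha′ carbon of 8; the new azaenolate adds to the methoxy-bearing carbon (C2–C3) and the ester enolate expels methoxide (E1cB), restoring C1=C2. The closest known reactions are the alpha,alpha′-annulation of ketone enamines with 2-(bromomethyl)acrylates and the stepwise double alkylation of this hydrazone; new are the azaenolate as double nucleophile and the addition–elimination that keeps the ring alkene. The carbocycle closes 6-endo-trig onto a dioxane that must carry both new C–C bonds on one face, so C3 can only form cis to C5; it is set by the tether, against the intrinsic trans preference of the auxiliary, which an intramolecular step should tolerate. The step needs regioselectivity in the first bond, because bonding first at the methoxy carbon would lead to the mirror-image bicycle; the primary bromide against a hindered, deactivated acceptor should secure it. It also needs conjugate addition instead of 6-exo acylation at the ester carbonyl, which rests on the 1,4-preference of hydrazone azaenolates towards enoates. Biphasic oxalic acid then cleaves the C=N bond without epimerisation and returns the auxiliary. The bridgeheads of 10 cannot enolise, so it is protected from the aromatisation that threatens a monocyclic 4-oxo shikimate.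

Step 5
Reactants: 10 methyl (1S,5R)-3,3-dimethyl-9-oxo-2,4-dioxabicyclo[3.3.1]non-6-ene-7-carboxylate
Product: 12 methyl (3R,4S,5S)-5-hydroxy-3,4-(isopropylidenedioxy)cyclohex-1-ene-1-carboxylate (methyl 3,4-O-isopropylidene-5-epi-shikimate), via bridged alcohol 11 (not isolated)
Conditions: NaBH4, MeOH, −40 °C; then CSA (cat.), acetone, 0 °C
Reagents that add atoms: none
Why: Hydride reduction under steric approach control, then acid-catalysed acetal migration; the acetal side of the carbonyl in 10 is covered by the acetal carbon and a methyl, so NaBH4 should attack from the alkene side and place O4 cis to O3 and O5 (9S in 11, the natural C4 configuration). The strained bridging dioxane of 11 should then open at the more basic, non-allylic O5 and reclose on O4 as the cis-fused dioxolane, freeing the one hydroxyl that must be inverted.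

Step 6
Reactants: 12 methyl 3,4-O-isopropylidene-5-epi-shikimate; 13 (R)-2-methylbutanoic acid
Product: 14 methyl (3R,4S,5R)-3,4-(isopropylidenedioxy)-5-{[(2R)-2-methylbutanoyl]oxy}cyclohex-1-ene-1-carboxylate
Conditions: PPh3, DIAD, THF, 0 °C → rt
Reagents that add atoms: none
Why: Mitsunobu esterification; the alkoxyphosphonium of the only free hydroxyl is displaced by the carboxylate from the face opposite the fused acetonide, which inverts C5 to the natural R configuration and installs the first branched ester in the same operation.

Step 7
Reactants: 14 methyl 3,4-O-isopropylidene-5-O-[(2R)-2-methylbutanoyl]shikimate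
Product: 15 methyl (3R,4R,5R)-3,4-dihydroxy-5-{[(2R)-2-methylbutanoyl]oxy}cyclohex-1-ene-1-carboxylate
Conditions: AcOH–H2O (4:1), 45 °C
Reagents that add atoms: none
Why: Acid-catalysed hydrolysis of the cis-fused acetonide; the secondary ester and the enoate tolerate aqueous acetic acid, and acidic conditions keep acyl migration from O5 to O4 slow.

Step 8
Reactants: 15 methyl 5-O-[(2R)-2-methylbutanoyl]shikimate
Product: 17 methyl (3R,4S,5R)-3-(acetyloxy)-4-hydroxy-5-{[(2R)-2-methylbutanoyl]oxy}cyclohex-1-ene-1-carboxylate, via cyclic orthoacetate 16 (not isolated)
Conditions: MeC(OMe)3, CSA (cat.), CH2Cl2, rt; then AcOH–H2O (4:1), rt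
Reagents that add atoms: trimethyl orthoacetate (CC(OC)(OC)OC); water (O)
Why: Orthoester formation on the cis-3,4-diol and mild acid hydrolysis; the hemi-orthoester collapses to the ester on the pseudoaxial oxygen (O3) and the free equatorial hydroxyl (O4), the usual outcome for cis-diols on six-membered rings.

Step 9
Reactants: 17 methyl 3-O-acetyl-5-O-[(2R)-2-methylbutanoyl]shikimate; 13 (R)-2-methylbutanoic acid
Product: 18 methyl (3R,4S,5R)-3-(acetyloxy)-4,5-bis{[(2R)-2-methylbutanoyl]oxy}cyclohex-1-ene-1-carboxylate (CNP0132712.1)
Conditions: DCC, DMAP (cat.), CH2Cl2, 0 °C
Reagents that add atoms: none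
Why: Steglich esterification of the last, hindered secondary hydroxyl; low temperature and catalytic DMAP keep acetyl migration from O3 and epimerisation of the alpha-branched acyl donor slow relative to acyl transfer.

## Compound list

1 | methyl propanoate | CCC(=O)OC | starting material
2 | sodium enolate of methyl 2-formylpropanoate (sodium 3-methoxy-2-methyl-3-oxoprop-1-en-1-olate) | [Na+].[O-]C=C(C)C(=O)OC | intermediate (not isolated)
3 | methyl (2E)-3-methoxy-2-methylprop-2-enoate | CO/C=C(\C)C(=O)OC | intermediate
4 | methyl (2Z)-2-(bromomethyl)-3-methoxyprop-2-enoate | CO/C=C(\CBr)C(=O)OC | intermediate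
5 | 2,2-dimethyl-1,3-dioxan-5-one | CC1(C)OCC(=O)CO1 | starting material
6 | (S)-1-amino-2-(methoxymethyl)pyrrolidine (SAMP) | COC[C@@H]1CCCN1N | starting material
7 | (2S)-N-(2,2-dimethyl-1,3-dioxan-5-ylidene)-2-(methoxymethyl)pyrrolidin-1-amine | COC[C@@H]1CCCN1N=C1COC(C)(C)OC1 | intermediate
8 | methyl (2E)-2-{[(4S)-5-{[(2S)-2-(methoxymethyl)pyrrolidin-1-yl]imino}-2,2-dimethyl-1,3-dioxan-4-yl]methyl}-3-methoxyprop-2-enoate | CO/C=C(\C[C@@H]1OC(C)(C)OCC1=NN1CCC[C@H]1COC)C(=O)OC | intermediate (not isolated)
9 | methyl (1S,5R)-9-{[(2S)-2-(methoxymethyl)pyrrolidin-1-yl]imino}-3,3-dimethyl-2,4-dioxabicyclo[3.3.1]non-6-ene-7-carboxylate | COC(=O)C1=C[C@H]2OC(C)(C)O[C@@H](C1)C2=NN1CCC[C@H]1COC | intermediate (not isolated)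
10 | methyl (1S,5R)-3,3-dimethyl-9-oxo-2,4-dioxabicyclo[3.3.1]non-6-ene-7-carboxylate (3,5-O-isopropylidene-4-dehydro-5-epi-shikimate methyl ester) | COC(=O)C1=C[C@H]2OC(C)(C)O[C@@H](C1)C2=O | intermediate
11 | methyl (1S,5R,9S)-9-hydroxy-3,3-dimethyl-2,4-dioxabicyclo[3.3.1]non-6-ene-7-carboxylate (hydroxyl on the side of the acetal bridge; O3, O4, O5 all cis) | COC(=O)C1=C[C@H]2OC(C)(C)O[C@@H](C1)[C@@H]2O | intermediate (not isolated)
12 | methyl (3R,4S,5S)-5-hydroxy-3,4-(isopropylidenedioxy)cyclohex-1-ene-1-carboxylate (methyl 3,4-O-isopropylidene-5-epi-shikimate) | COC(=O)C1=C[C@H]2OC(C)(C)O[C@H]2[C@@H](O)C1 | intermediate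
13 | (R)-2-methylbutanoic acid | CC[C@@H](C)C(=O)O | starting material
14 | methyl (3R,4S,5R)-3,4-(isopropylidenedioxy)-5-{[(2R)-2-methylbutanoyl]oxy}cyclohex-1-ene-1-carboxylate | COC(=O)C1=C[C@H]2OC(C)(C)O[C@H]2[C@H](OC(=O)[C@H](C)CC)C1 | intermediate
15 | methyl (3R,4R,5R)-3,4-dihydroxy-5-{[(2R)-2-methylbutanoyl]oxy}cyclohex-1-ene-1-carboxylate | COC(=O)C1=C[C@@H](O)[C@@H](O)[C@H](OC(=O)[C@H](C)CC)C1 | intermediate
16 | 3,4-O-(1-methoxyethylidene) orthoester of 15 (both epimers at the orthoester carbon) | COC(=O)C1=C[C@H]2OC(C)(OC)O[C@H]2[C@H](OC(=O)[C@H](C)CC)C1 | intermediate (not isolated)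
17 | methyl (3R,4S,5R)-3-(acetyloxy)-4-hydroxy-5-{[(2R)-2-methylbutanoyl]oxy}cyclohex-1-ene-1-carboxylate | COC(=O)C1=C[C@@H](OC(C)=O)[C@@H](O)[C@H](OC(=O)[C@H](C)CC)C1 | intermediate
18 | methyl (3R,4S,5R)-3-(acetyloxy)-4,5-bis{[(2R)-2-methylbutanoyl]oxy}cyclohex-1-ene-1-carboxylate | CC[C@@H](C)C(=O)O[C@@H]1[C@H](OC(C)=O)C=C(C(=O)OC)C[C@H]1OC(=O)[C@H](C)CC | target

## Step count and least certain steps

Total step count: 9. Longest linear sequence: 8 steps (1, 2, 4, 5, 6, 7, 8, 9).

Step 4 (key step). The most likely failures are:
- the second ring-forming event does not occur, because the closure must run against the facial bias of the auxiliary and through a boat-shaped acetal;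
- acylation at the ester carbonyl competes with conjugate addition;
- partial first bonding at the methoxy carbon erodes enantiopurity.

The fallback uses only established operations. It sets out from 5 and comes back at 10.
- Condensation of 5 with pyrrolidine gives the enamine 1-(2,2-dimethyl-4H-1,3-dioxin-5-yl)pyrrolidine F1.
- F1 undergoes the classical enamine alpha,alpha′-annulation with methyl 2-(bromomethyl)acrylate (Et3N, MeCN, reflux; aqueous AcOH) to the achiral saturated bicyclic keto ester F2.
- The bridgeheads of F2 cannot enolise, so LiN(i-Pr)2 deprotonates only the ester alpha-carbon, and PhSeBr gives the selenide F3.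
- H2O2 oxidises F3 to the selenoxide F4. Its syn-elimination into either ring methylene gives the racemate, 10 together with its enantiomer F5.
- Preparative chromatography on a chiral stationary phase separates the two, and 10 re-enters at step 5.

Step 5. The most likely failure is incomplete regiocontrol in the acetal shift, with reclosure on the O5 side giving the 4,5-fused isomer. Hydride delivery from the acetal face is not expected; it would give the C4 epimer and would call for the mirror-image auxiliary series. The fallback uses the other regioisomer productively. It sets out from 11 and comes back at 17.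
- The 4,5-O-isopropylidene isomer F6, with a free allylic 3-hydroxyl, is separated and acetylated (Ac2O, pyridine) to the acetate F7.
- Aqueous acetic acid removes the acetonide to the cis-4,5-diol F8.
- A Mitsunobu reaction with one equivalent of 13 should esterify the less hindered C5 carbinol with inversion, giving 17 directly.

Step 6. The most likely failure is elimination of the activated C5 oxygen towards C6, followed by aromatisation, which can outrun substitution because an aliphatic acid is a weak Mitsunobu partner. The fallback separates activation from substitution. It sets out from 12 and comes back at 14.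
- 12 is converted into the triflate F9 (Tf2O, pyridine, CH2Cl2, −20 °C).
- F9 is displaced at rt in DMF by cesium (R)-2-methylbutanoate F10, made from 13 and Cs2CO3.

Step 8. The most likely failure is unselective collapse of the orthoester, or acetyl shift between O3 and O4, giving the regioisomeric monoacetate. The fallback reverses the order of the two acylations. It sets out from 15 and comes back at 18.
- Bu2SnO (toluene, reflux) gives the dibutylstannylene acetal F11.
- F11 is acylated on the equatorial O4 by (R)-2-methylbutanoyl chloride F12 (from 13 and (COCl)2), giving the 4,5-diester F13 with a free 3-hydroxyl.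
- Acetylation (Ac2O, pyridine) gives 18.

## Further compounds

F1 | step 4 | 1-(2,2-dimethyl-4H-1,3-dioxin-5-yl)pyrrolidine | CC1(C)OCC(N2CCCC2)=CO1
F2 | step 4 | methyl (1R,5S)-3,3-dimethyl-9-oxo-2,4-dioxabicyclo[3.3.1]nonane-7-carboxylate (achiral, either C7 epimer) | COC(=O)C1C[C@@H]2OC(C)(C)O[C@H](C1)C2=O
F3 | step 4 | methyl (1R,5S)-3,3-dimethyl-9-oxo-7-(phenylselanyl)-2,4-dioxabicyclo[3.3.1]nonane-7-carboxylate | COC(=O)C1([Se]c2ccccc2)C[C@@H]2OC(C)(C)O[C@H](C1)C2=O
F4 | step 4 | methyl (1R,5S)-3,3-dimethyl-9-oxo-7-(phenylseleninyl)-2,4-dioxabicyclo[3.3.1]nonane-7-carboxylate | COC(=O)C1([Se](=O)c2ccccc2)C[C@@H]2OC(C)(C)O[C@H](C1)C2=O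
F5 | step 4 | methyl (1R,5S)-3,3-dimethyl-9-oxo-2,4-dioxabicyclo[3.3.1]non-6-ene-7-carboxylate (enantiomer of 10) | COC(=O)C1=C[C@@H]2OC(C)(C)O[C@H](C1)C2=O
F6 | step 5 | methyl 4,5-O-isopropylidene-5-epi-shikimate | COC(=O)C1=C[C@@H](O)[C@H]2OC(C)(C)O[C@H]2C1
F7 | step 5 | methyl 3-O-acetyl-4,5-O-isopropylidene-5-epi-shikimate | COC(=O)C1=C[C@@H](OC(C)=O)[C@H]2OC(C)(C)O[C@H]2C1
F8 | step 5 | methyl 3-O-acetyl-5-epi-shikimate | COC(=O)C1=C[C@@H](OC(C)=O)[C@@H](O)[C@@H](O)C1
F9 | step 6 | methyl 3,4-O-isopropylidene-5-O-(trifluoromethanesulfonyl)-5-epi-shikimate | COC(=O)C1=C[C@H]2OC(C)(C)O[C@H]2[C@@H](OS(=O)(=O)C(F)(F)F)C1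
F10 | step 6 | cesium (R)-2-methylbutanoate | [Cs+].CC[C@@H](C)C([O-])=O
F11 | step 8 | 3,4-O-dibutylstannylene acetal of 15 | COC(=O)C1=C[C@H]2O[Sn](CCCC)(CCCC)O[C@H]2[C@H](OC(=O)[C@H](C)CC)C1
F12 | step 8 | (R)-2-methylbutanoyl chloride | CC[C@@H](C)C(Cl)=O
F13 | step 8 | methyl 4,5-bis-O-[(2R)-2-methylbutanoyl]shikimate | COC(=O)C1=C[C@@H](O)[C@@H](OC(=O)[C@H](C)CC)[C@H](OC(=O)[C@H](C)CC)C1
A1 | alternative 1 | furan | c1ccoc1
A2 | alternative 1 | 3-acryloyloxazolidin-2-one | C=CC(=O)N1CCOC1=O
A3 | alternative 1 | endo 3-(7-oxabicyclo[2.2.1]hept-5-ene-2-carbonyl)oxazolidin-2-one | O=C(N1CCOC1=O)[C@H]2C[C@H]3C=C[C@@H]2O3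
A4 | alternative 2 | 4-methoxybenzyloxyacetaldehyde | COc1ccc(COCC=O)cc1
A5 | alternative 2 | methyl 2-(diethoxyphosphoryl)acrylate | C=C(C(=O)OC)P(=O)(OCC)OCC
A6 | alternative 2 | tert-butyldimethylsilyloxyacetaldehyde | CC(C)(C)[Si](C)(C)OCC=O
A7 | alternative 2 | methyl 3-O-(tert-butyldimethylsilyl)-5-O-(4-methoxybenzyl)shikimate | COC(=O)C1=C[C@@H](O[Si](C)(C)C(C)(C)C)[C@@H](O)[C@H](OCc2ccc(OC)cc2)C1
A8 | alternative 3 | D-lyxose (open-chain form) | O=C[C@@H](O)[C@@H](O)[C@H](O)CO
A9 | alternative 3 | methyl (2E)-2,3,7-trideoxy-7-iodo-4,5-O-isopropylidene-6-O-(tert-butyldimethylsilyl)-D-lyxo-hept-2-enoate | COC(=O)/C=C/[C@H]1OC(C)(C)O[C@H]1[C@H](O[Si](C)(C)C(C)(C)C)CI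
A10 | alternative 3 | methyl 3,4-O-isopropylidene-5-O-(tert-butyldimethylsilyl)shikimate | COC(=O)C1=C[C@H]2OC(C)(C)O[C@H]2[C@H](O[Si](C)(C)C(C)(C)C)C1
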